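**Strategy.** The plan cuts the seven-membered ring where it meets the central benzene ring: at the bonds from two adjacent ring carbons (C4 and C5 of the first dihydrobenzofuran) to the benzylic CH2 and to the methine that later becomes C3 of the second dihydrobenzofuran. These carbons are ortho to each other and C5 is flanked by an oxygen on C6, so a palladium/norbornene (Catellani) annulation applies: a 5-iodo-dihydrobenzofuran (C6 oxygen as MOM ether) and an enantiopure 2,2-diarylethyl bromide bearing an ortho stilbene are joined by C4–H alkylation and 7-exo Heck closure at C5 in one operation. Acid then closes the second dihydrobenzofuran onto the resulting exocyclic alkene.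

Key step: step 12

Remark on locants: the first dihydrobenzofuran is numbered O1, C2, C3, C3a, C4–C7, C7a; its benzo ring is the central benzene ring of the target.
Remark on the catalysts: the sense of induction in steps 6 and 7 is assigned by analogy; should a catalyst favour the antipode, its mirror-image form (step 6) or its quinidine-derived pseudoenantiomer (step 7) is used, with nothing else changed.

Step 1
Reactants: 1 resorcinol; 2 3,5-dimethoxybenzoic acid
Product: 3 (2,4-dihydroxyphenyl)(3,5-dimethoxyphenyl)methanone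
Conditions: BF3·OEt2 (as solvent), 90 °C; aqueous NaOAc work-up
Reagents that add atoms: none
Why: Friedel–Crafts acylation in which the BF3-activated acid attacks resorcinol at C4 (para to one hydroxyl, ortho to the other), while the chelated carbonyl of the product deactivates it towards a second acylation.

Step 2
Reactants: 3
Product: 4 (3,5-dimethoxyphenyl)[2-hydroxy-4-(methoxymethoxy)phenyl]methanone
Conditions: MOMCl (1.05 equiv), K2CO3, acetone, 0 °C → rt
Reagents that add atoms: chloromethyl methyl ether (MOMCl), COCCl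
Why: Williamson etherification that discriminates the two phenols, because the 2-hydroxyl is held in a hydrogen bond to the ketone and only the 4-hydroxyl is alkylated at room temperature.

Step 3
Reactants: 4
Product: 5 (3,5-dimethoxyphenyl)[2-hydroxy-5-iodo-4-(methoxymethoxy)phenyl]methanone
Conditions: NIS (1.05 equiv), MeCN, 0 °C → rt
Reagents that add atoms: N-iodosuccinimide (NIS), O=C1CCC(=O)N1I
Why: Electrophilic aromatic iodination directed by the free phenol to its para position C5 (also ortho to the MOM ether), whereas C3 lies between two oxygens and the dimethoxybenzoyl ring is deactivated by the carbonyl.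

Step 4
Reactants: 5; 6 4-methoxybenzyl chloride
Product: 7 (3,5-dimethoxyphenyl){5-iodo-2-[(4-methoxyphenyl)methoxy]-4-(methoxymethoxy)phenyl}methanone
Conditions: K2CO3, n-Bu4NI (cat.), DMF, 70 °C
Reagents that add atoms: none
Why: Williamson etherification of the chelated phenol under forcing conditions, which installs the benzylic CH2 that becomes C2 of the first dihydrobenzofuran.

Step 5
Reactants: 7
Product: 8 hydrazone of ketone 7 (mixture of C=N isomers)
Conditions: N2H4·H2O (10 equiv), AcOH (cat.), EtOH, 80 °C
Reagents that add atoms: hydrazine (as hydrate), NN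
Why: Acid-catalysed condensation of the diaryl ketone with hydrazine gives the hydrazone, the stable precursor of a donor/donor diazo compound, and the aryl iodide, MOM ether and benzyl ether are inert to it.

Step 6
Reactants: 8
Product: 10 (2S,3R)-3-(3,5-dimethoxyphenyl)-5-iodo-6-(methoxymethoxy)-2-(4-methoxyphenyl)-2,3-dihydro-1-benzofuran (2,3-cis), via diaryldiazomethane 9 (not isolated)
Conditions: MnO2, CH2Cl2, 0 °C; filter; Rh2(R-PTAD)4 [dirhodium tetrakis((R)-(1-adamantyl)(phthalimido)acetate)] (1 mol%), CH2Cl2, 0 °C → rt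
Reagents that add atoms: none
Why: MnO2 dehydrogenates the hydrazone to 9, whose rhodium carbene undergoes intramolecular 1,5 C–H insertion into the activated ArCH2–O bond (donor/donor carbene C–H insertion), a concerted insertion that should give the 2,3-cis product with C3 (and with it C2) fixed by the chiral carboxylate ligands.

Step 7
Reactants: 11 3,5-dimethoxyphenol; 12 (E)-2,4-dimethoxy-1-(2-nitroethenyl)benzene
Product: 13 2-[(1R)-1-(2,4-dimethoxyphenyl)-2-nitroethyl]-3,5-dimethoxyphenol
Conditions: squaramide of 3,5-bis(trifluoromethyl)aniline and 9-amino-9-deoxy-epi-quinine (10 mol%), CH2Cl2, −20 °C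
Reagents that add atoms: none
Why: Organocatalytic enantioselective Friedel–Crafts (conjugate) alkylation of an electron-rich phenol, in which the squaramide binds the nitro group and the quinuclidine the phenol OH, so that the ortho carbon (para to a methoxy group) adds to one face of the nitroalkene and sets the diarylmethine centre.

Step 8
Reactants: 13
Product: 14 2-[(1R)-1-(2,4-dimethoxyphenyl)-2-nitroethyl]-3,5-dimethoxyphenyl trifluoromethanesulfonate
Conditions: Tf2O, pyridine, CH2Cl2, −20 → 0 °C
Reagents that add atoms: trifluoromethanesulfonic anhydride (Tf2O), O=S(=O)(OS(=O)(=O)C(F)(F)F)C(F)(F)F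
Why: O-sulfonylation of the phenol to the aryl triflate gives the handle for the later cross-coupling, and pyridine is too weak a base to form the nitronate.

Step 9
Reactants: 14
Product: 17 2-[(1R)-1-(2,4-dimethoxyphenyl)-2-hydroxyethyl]-3,5-dimethoxyphenyl trifluoromethanesulfonate, via sodium nitronate 15 (not isolated), via aldehyde 16 (not isolated)
Conditions: NaOMe (1.1 equiv), MeOH/CH2Cl2, 0 °C; O3, −78 °C; then NaBH4, −78 → 0 °C
Reagents that add atoms: ozone, [O-][O+]=O
Why: Ozonolytic Nef reaction of the nitronate followed by borohydride reduction in the same flask at low temperature, so that the enolisable α,α-diaryl aldehyde 16 is reduced before it can racemise.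

Step 10
Reactants: 17; 18 (E)-2-(4-methoxyphenyl)ethenylboronic acid pinacol ester
Product: 19 (2R)-2-(2,4-dimethoxyphenyl)-2-{2,4-dimethoxy-6-[(E)-2-(4-methoxyphenyl)ethenyl]phenyl}ethan-1-ol
Conditions: Pd(OAc)2 (5 mol%), SPhos (10 mol%), K3PO4, THF/H2O, 60 °C
Reagents that add atoms: none
Why: Suzuki–Miyaura coupling of the hindered, electron-rich aryl triflate with the (E)-alkenyl boronate under a dialkylbiarylphosphine ligand, with retention of alkene geometry and no effect on the remote stereocentre.

Step 11
Reactants: 19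
Product: 20 2-[(1R)-2-bromo-1-(2,4-dimethoxyphenyl)ethyl]-1,5-dimethoxy-3-[(E)-2-(4-methoxyphenyl)ethenyl]benzene
Conditions: CBr4, PPh3, CH2Cl2, 0 °C
Reagents that add atoms: carbon tetrabromide, BrC(Br)(Br)Br
Why: Appel bromination, an SN2 displacement of the alkoxyphosphonium by bromide at the primary carbon under neutral conditions, which leaves the adjacent stereocentre and the stilbene untouched.

Step 12
Reactants: 10; 20
Product: 21 annulated cis-dihydrobenzofuran: C4 of 10 bonded to the CH2 and C5 to the alkene carbon of a new cycloheptene that carries an exocyclic (E)-4-methoxybenzylidene group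
Conditions: Pd(OAc)2 (10 mol%), P(2-furyl)3 (22 mol%), norbornene (2 equiv), Cs2CO3 (3 equiv), MeCN (0.05 M), 90 °C, sealed tube
Reagents that add atoms: none
Why: Zerovalent palladium inserts into the C5–I bond of 10, norbornene inserts syn and C4–H palladation gives the aryl–norbornyl palladacycle of divalent palladium; SN2-type oxidative addition of the primary bromide 20 (to tetravalent palladium) and C(sp2)–C(sp3) reductive elimination forge C4–CH2, and because both ortho positions are then substituted (C6–OMOM and the new alkyl group) norbornene is expelled by β-carbon elimination. The C5–palladium species then adds syn across the tethered (E)-stilbene at the carbon attached to the dimethoxyarene, closing the seven-membered ring in the 7-exo-trig mode, and β-hydride elimination of the only available hydrogen leaves the exocyclic trisubstituted alkene. The closest known reaction type is the Catellani ortho-alkylation/intramolecular Mizoroki–Heck annulation of ortho-substituted aryl iodides with bromoalkyl-tethered alkenes. No stereocentre is created: the (R) diarylmethine of 20 and the two centres of 10 have no acidic or ionisable neighbour under carbonate and are carried through, and the ring alkene carbon becomes a stereocentre only in step 13. The step needs alkylation before Heck coupling (norbornene in excess inserts faster than the hindered internal stilbene), a single C–H site (C4 is the only free ortho position) and exo over endo closure (7-exo places palladium on the benzylic carbon).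

Step 13
Reactants: 21
Product: 23 octa-O-methyl ether of the target (both dihydrobenzofurans trans), via free phenol 22 (not isolated)
Conditions: HCl, MeOH/THF, 50 °C; evaporate; then TFA, CH2Cl2 (5 mM), 0 °C → rt
Reagents that add atoms: none
Why: Acid first cleaves the MOM acetal to phenol 22, then protonates the exocyclic alkene at its ring carbon to a 4-methoxybenzyl cation that the phenol captures (acid-mediated hydroalkoxylation to a trans-2,3-diaryl-dihydrobenzofuran, the new C3 being set by the diarylmethine centre because only one C3 configuration lets the ring-fused C2 avoid the pseudo-axial 2,4-dimethoxyphenyl group), and the same medium ionises and recloses the benzylic C2–O bond of the first dihydrobenzofuran so that its cis isomer epimerises at C2 to the more stable trans isomer with C3 untouched.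

Step 14
Reactants: 23
Product: 24 target CNP0154047.1
Conditions: BBr3 (16 equiv), CH2Cl2, −78 °C → rt; MeOH, then aqueous NaHCO3
Reagents that add atoms: none
Why: Lewis-acid cleavage of all eight aryl methyl ethers by BBr3, the standard final step for permethylated resveratrol oligomers, with the two trans-dihydrobenzofurans expected to survive because their C–O bonds are secondary alkyl aryl ethers held in five-membered rings.

**Compound list**

1 | resorcinol | Oc1cccc(O)c1 | starting material
2 | 3,5-dimethoxybenzoic acid | COc1cc(OC)cc(C(=O)O)c1 | starting material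
3 | (2,4-dihydroxyphenyl)(3,5-dimethoxyphenyl)methanone | COc1cc(OC)cc(C(=O)c2ccc(O)cc2O)c1 | intermediate
4 | (3,5-dimethoxyphenyl)[2-hydroxy-4-(methoxymethoxy)phenyl]methanone | COCOc1ccc(C(=O)c2cc(OC)cc(OC)c2)c(O)c1 | intermediate
5 | (3,5-dimethoxyphenyl)[2-hydroxy-5-iodo-4-(methoxymethoxy)phenyl]methanone | COCOc1cc(O)c(C(=O)c2cc(OC)cc(OC)c2)cc1I | intermediate
6 | 4-methoxybenzyl chloride | COc1ccc(CCl)cc1 | starting material
7 | (3,5-dimethoxyphenyl){5-iodo-2-[(4-methoxyphenyl)methoxy]-4-(methoxymethoxy)phenyl}methanone | COCOc1cc(OCc2ccc(OC)cc2)c(C(=O)c2cc(OC)cc(OC)c2)cc1I | intermediate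
8 | hydrazone of 7 (C=N isomer mixture) | COCOc1cc(OCc2ccc(OC)cc2)c(C(=NN)c2cc(OC)cc(OC)c2)cc1I | intermediate
9 | diaryldiazomethane from 8 | COCOc1cc(OCc2ccc(OC)cc2)c(C(=[N+]=[N-])c2cc(OC)cc(OC)c2)cc1I | intermediate (not isolated)
10 | (2S,3R)-3-(3,5-dimethoxyphenyl)-5-iodo-6-(methoxymethoxy)-2-(4-methoxyphenyl)-2,3-dihydro-1-benzofuran (2,3-cis) | COc1ccc([C@H]2Oc3cc(OCOC)c(I)cc3[C@H]2c2cc(OC)cc(OC)c2)cc1 | intermediate
11 | 3,5-dimethoxyphenol | COc1cc(O)cc(OC)c1 | starting material
12 | (E)-2,4-dimethoxy-1-(2-nitroethenyl)benzene | COc1ccc(/C=C/[N+](=O)[O-])c(OC)c1 | starting material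
13 | 2-[(1R)-1-(2,4-dimethoxyphenyl)-2-nitroethyl]-3,5-dimethoxyphenol | [O-][N+](=O)C[C@H](c1ccc(OC)cc1OC)c1c(OC)cc(OC)cc1O | intermediate
14 | 2-[(1R)-1-(2,4-dimethoxyphenyl)-2-nitroethyl]-3,5-dimethoxyphenyl trifluoromethanesulfonate | [O-][N+](=O)C[C@H](c1ccc(OC)cc1OC)c1c(OC)cc(OC)cc1OS(=O)(=O)C(F)(F)F | intermediate
15 | sodium nitronate of 14 | [Na+].[O-][N+]([O-])=C[C@H](c1ccc(OC)cc1OC)c1c(OC)cc(OC)cc1OS(=O)(=O)C(F)(F)F | intermediate (not isolated)
16 | 2-[(1R)-1-(2,4-dimethoxyphenyl)-2-oxoethyl]-3,5-dimethoxyphenyl trifluoromethanesulfonate | O=C[C@H](c1ccc(OC)cc1OC)c1c(OC)cc(OC)cc1OS(=O)(=O)C(F)(F)F | intermediate (not isolated)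
17 | 2-[(1R)-1-(2,4-dimethoxyphenyl)-2-hydroxyethyl]-3,5-dimethoxyphenyl trifluoromethanesulfonate | OC[C@H](c1ccc(OC)cc1OC)c1c(OC)cc(OC)cc1OS(=O)(=O)C(F)(F)F | intermediate
18 | (E)-2-(4-methoxyphenyl)ethenylboronic acid pinacol ester | COc1ccc(/C=C/B2OC(C)(C)C(C)(C)O2)cc1 | starting material
19 | (2R)-2-(2,4-dimethoxyphenyl)-2-{2,4-dimethoxy-6-[(E)-2-(4-methoxyphenyl)ethenyl]phenyl}ethan-1-ol | OC[C@H](c1ccc(OC)cc1OC)c1c(OC)cc(OC)cc1/C=C/c1ccc(OC)cc1 | intermediate
20 | 2-[(1R)-2-bromo-1-(2,4-dimethoxyphenyl)ethyl]-1,5-dimethoxy-3-[(E)-2-(4-methoxyphenyl)ethenyl]benzene | BrC[C@H](c1ccc(OC)cc1OC)c1c(OC)cc(OC)cc1/C=C/c1ccc(OC)cc1 | intermediate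
21 | annulation product: the (2S,3R)-cis-dihydrobenzofuran of 10 with the fused seven-membered ring C4–CH2–CH(2,4-dimethoxyphenyl)[R]–(3,5-dimethoxy-1,2-phenylene)–C(=CH–C6H4-4-OMe)[E]–C5; 6-OMOM retained | COc1ccc([C@H]2Oc3cc(OCOC)c4c(c3[C@H]2c2cc(OC)cc(OC)c2)C[C@H](c2ccc(OC)cc2OC)c2c(OC)cc(OC)cc2/C4=C\c2ccc(OC)cc2)cc1 | intermediate
22 | free C6 phenol of 21 (MOM removed, otherwise unchanged) | COc1ccc([C@H]2Oc3cc(O)c4c(c3[C@H]2c2cc(OC)cc(OC)c2)C[C@H](c2ccc(OC)cc2OC)c2c(OC)cc(OC)cc2/C4=C\c2ccc(OC)cc2)cc1 | intermediate (not isolated)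
23 | octa-O-methyl ether of the target; both dihydrobenzofurans trans, all five stereocentres R | COc1ccc([C@@H]2Oc3cc4c5c(c3[C@H]2c2cc(OC)cc(OC)c2)C[C@H](c2ccc(OC)cc2OC)c2c(OC)cc(OC)cc2[C@H]5[C@H](c2ccc(OC)cc2)O4)cc1 | intermediate
24 | CNP0154047.1 (octaphenol; both dihydrobenzofurans trans, all five stereocentres R) | Oc1ccc([C@@H]2Oc3cc4c5c(c3[C@H]2c2cc(O)cc(O)c2)C[C@H](c2ccc(O)cc2O)c2c(O)cc(O)cc2[C@H]5[C@H](c2ccc(O)cc2)O4)cc1 | target

**Step count and risks**

Total step count: 14. Longest linear sequence: 9 steps (steps 1–6, then 12–14); the second branch (steps 7–11) has 5 steps.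

Most likely to fail, in this order:

1. Step 12. Oxidative addition of the β-branched bromide to the palladacycle may be slow. The electrophile can then be lost by base-induced elimination of HBr (the diarylmethine hydrogen is doubly benzylic) or by aryl-assisted ionisation through the dimethoxyphenyl ring. Palladation of the crowded C4–H next to the ring fusion may also lag. The fallback replaces the alkyl electrophile by an acyl one, sets out from 19 and 10, and comes back at 21. Oxidation of 19 (TEMPO, PhI(OAc)2, MeCN/H2O) gives the diarylacetic acid F1, and pivaloyl chloride/Et3N converts it into the mixed pivalic anhydride F2. Palladium/norbornene ortho-acylation of 10 with F2 (Pd(OAc)2, P(2-furyl)3, norbornene, Cs2CO3, toluene, 100 °C), terminated by the same intramolecular Heck closure, gives the cycloheptenone F3. This acyl oxidative addition needs no SN2 step and the electrophile cannot eliminate. The diarylmethine of F3 is α to the ketone and epimerises freely, so it is set again by Noyori transfer hydrogenation with dynamic kinetic resolution (RuCl(p-cymene)[(R,R)-TsDPEN], HCO2H/Et3N), which should give the cis-alcohol F4. PhOC(S)Cl/DMAP gives the thionocarbonate F5, and Barton–McCombie deoxygenation (Bu3SnH, AIBN, toluene, 80 °C) returns to 21.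

2. Step 13. Three acid-driven events must finish in one flask. Epimerisation of the first dihydrobenzofuran may be incomplete when ring closure is done, and longer exposure may erode its C3 centre (proton loss from the open cation) or cause cation–arene alkylation between molecules. Protonation of the alkene may also occur with poor facial selectivity. The fallback sets the first dihydrobenzofuran trans before the coupling, so that the last acid step only has to unmask and cyclise; it sets out from 10 and comes back at 23. HCl/MeOH removes the MOM group to give the cis-iodophenol F6, and TFA/CH2Cl2 at 0 °C epimerises it to the trans-iodophenol F7. MOMCl/i-Pr2NEt gives the trans MOM ether F8, and the conditions of step 12 with 20 give the trans annulation product F9. A short acid treatment (HCl/MeOH, then brief TFA) gives, through the trans phenol F10, compound 23.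

3. Step 9. The α,α-diaryl aldehyde enolises easily, so partial racemisation may occur before reduction, and ozone may attack the dimethoxyarenes. The fallback avoids the aldehyde, sets out from 14 and comes back at 17. Oxidative Nef conversion of the nitro group to the acid (NaNO2, AcOH, DMSO, 35 °C) gives the diarylacetic acid F11, and BH3·SMe2 in THF reduces it to 17.

**Further compounds**

F1 | step 12 | (2R)-2-(2,4-dimethoxyphenyl)-2-{2,4-dimethoxy-6-[(E)-2-(4-methoxyphenyl)ethenyl]phenyl}acetic acid | OC(=O)[C@H](c1ccc(OC)cc1OC)c1c(OC)cc(OC)cc1/C=C/c1ccc(OC)cc1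
F2 | step 12 | mixed anhydride of F1 with pivalic acid | CC(C)(C)C(=O)OC(=O)[C@H](c1ccc(OC)cc1OC)c1c(OC)cc(OC)cc1/C=C/c1ccc(OC)cc1
F3 | step 12 | ketone analogue of 21 (C=O in place of the ring CH2; the diarylmethine centre is an equilibrating epimer pair and is drawn undefined) | COc1ccc([C@H]2Oc3cc(OCOC)c4c(c3[C@H]2c2cc(OC)cc(OC)c2)C(=O)C(c2ccc(OC)cc2OC)c2c(OC)cc(OC)cc2/C4=C\c2ccc(OC)cc2)cc1
F4 | step 12 | cis-alcohol from F3 (hydroxyl and 2,4-dimethoxyphenyl on the same face; diarylmethine arranged as in 21) | COc1ccc([C@H]2Oc3cc(OCOC)c4c(c3[C@H]2c2cc(OC)cc(OC)c2)[C@H](O)[C@H](c2ccc(OC)cc2OC)c2c(OC)cc(OC)cc2/C4=C\c2ccc(OC)cc2)cc1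
F5 | step 12 | O-phenyl thionocarbonate of F4 | COc1ccc([C@H]2Oc3cc(OCOC)c4c(c3[C@H]2c2cc(OC)cc(OC)c2)[C@H](OC(=S)Oc2ccccc2)[C@H](c2ccc(OC)cc2OC)c2c(OC)cc(OC)cc2/C4=C\c2ccc(OC)cc2)cc1
F6 | step 13 | (2S,3R)-3-(3,5-dimethoxyphenyl)-5-iodo-2-(4-methoxyphenyl)-2,3-dihydro-1-benzofuran-6-ol (cis) | COc1ccc([C@H]2Oc3cc(O)c(I)cc3[C@H]2c2cc(OC)cc(OC)c2)cc1
F7 | step 13 | (2R,3R)-3-(3,5-dimethoxyphenyl)-5-iodo-2-(4-methoxyphenyl)-2,3-dihydro-1-benzofuran-6-ol (trans) | COc1ccc([C@@H]2Oc3cc(O)c(I)cc3[C@H]2c2cc(OC)cc(OC)c2)cc1
F8 | step 13 | (2R,3R)-3-(3,5-dimethoxyphenyl)-5-iodo-6-(methoxymethoxy)-2-(4-methoxyphenyl)-2,3-dihydro-1-benzofuran (trans) | COc1ccc([C@@H]2Oc3cc(OCOC)c(I)cc3[C@H]2c2cc(OC)cc(OC)c2)cc1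
F9 | step 13 | trans-dihydrobenzofuran analogue of 21 | COc1ccc([C@@H]2Oc3cc(OCOC)c4c(c3[C@H]2c2cc(OC)cc(OC)c2)C[C@H](c2ccc(OC)cc2OC)c2c(OC)cc(OC)cc2/C4=C\c2ccc(OC)cc2)cc1
F10 | step 13 | trans-dihydrobenzofuran analogue of 22 | COc1ccc([C@@H]2Oc3cc(O)c4c(c3[C@H]2c2cc(OC)cc(OC)c2)C[C@H](c2ccc(OC)cc2OC)c2c(OC)cc(OC)cc2/C4=C\c2ccc(OC)cc2)cc1
F11 | step 9 | (2R)-2-(2,4-dimethoxyphenyl)-2-{2,4-dimethoxy-6-[(trifluoromethanesulfonyl)oxy]phenyl}acetic acid | OC(=O)[C@H](c1ccc(OC)cc1OC)c1c(OC)cc(OC)cc1OS(=O)(=O)C(F)(F)F
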